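## Retrosynthetic overview

1. Feature: in ring B (C1' ether carbon, C2' OH, C3'/C5'/C6' Br), C1' lies between C2'–OH and C6'–Br. This triad is read as C2 of a mirror-symmetric 2-aryloxycyclohexane-1,3-dione, with one carbonyl ending as C6'–Br and the other as C2'–OH.
2. The bromines at C2 and C4 (ring A) and at C3' and C5' (ring B) sit ortho and para to the two hydroxyls. They are disconnected first, as a late fourfold bromination of the bis-phenol, and the ring A hydroxyl travels as the methyl ether of guaiacol.
3. The 3-bromo-2-aryloxyphenol goes back by formal rehydrogenation to the 3-bromo-2-aryloxycyclohexenone, and from there by bromine-for-oxygen exchange to the dione.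
4. The dione is opened at C1'–C2' (retro-Claisen) to methyl 6-(2-methoxyphenoxy)-5-oxohexanoate. Its crowded aryl–O–C1' bond then becomes a simple SN2 union of guaiacol and methyl 6-bromo-5-oxohexanoate, itself made from methyl 5-chloro-5-oxopentanoate and trimethylsilyldiazomethane.
5. Ring order: ring A is bought. Ring B is the only ring built (step 3) and is aromatised in step 6.

Key step: step 3

Remark: the target holds no stereocentre, and rotation about the two aryl–oxygen bonds is taken as free, so no step has to set configuration. The cyclisation product is drawn as the diketone although it should exist largely as its enol.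

## Route

Step 1
Reactants: 1 methyl 5-chloro-5-oxopentanoate; 2 trimethylsilyldiazomethane
Product: 4 methyl 6-bromo-5-oxohexanoate, via methyl 6-diazo-5-oxohexanoate 3 (not isolated)
Conditions: TMSCHN2 (2 M in hexanes), MeCN/THF 1:1, 0 °C to rt; then 33% HBr in AcOH, 0 °C
Reagents that add atoms: hydrogen bromide, Br
Why: C-acylation of the diazoalkane by the acid chloride, with chloride taking the silyl group, gives the diazoketone (first stage of an Arndt–Eistert sequence), which HBr protonates on carbon so that bromide displaces N2 and bromine ends only on the terminal carbon C6, while the methyl ester is inert to both reagents.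

Step 2
Reactants: 4 methyl 6-bromo-5-oxohexanoate; 5 guaiacol
Product: 6 methyl 6-(2-methoxyphenoxy)-5-oxohexanoate
Conditions: K2CO3, acetone, rt to 40 °C
Reagents that add atoms: none
Why: Williamson ether synthesis, in which the phenoxide formed by the weak base displaces bromide by SN2 at a primary carbon activated by the neighbouring carbonyl, under conditions too mild to touch the ester or to enolise the ketone productively.

Step 3
Reactants: 6 methyl 6-(2-methoxyphenoxy)-5-oxohexanoate
Product: 8 2-(2-methoxyphenoxy)cyclohexane-1,3-dione, via potassium dionate 7 (not isolated)
Conditions: KOtBu (2 equiv), THF, slow addition of 6 (final about 0.05 M), 0 °C to rt; then 1 M HCl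
Reagents that add atoms: none
Why: tert-Butoxide equilibrates the enolates of 6, and the one at C6 (the OCH2 group, acidified by the ketone and by the aryloxy oxygen) adds through carbon to the ester carbonyl C1, after which the tetrahedral intermediate expels methoxide and leaves the bond that becomes C1'–C2' of ring B. The closest known reaction is the Dieckmann-type intramolecular Claisen cyclisation of 5-oxohexanoate esters to cyclohexane-1,3-diones. Ring B closes in the 6-(enolendo)-exo-trig mode, which is a favoured closure. No stereocentre arises, because C2 of 8 lies on the mirror plane of the dione and is enolised. The step needs C-acylation at C6 and ring closure ahead of bimolecular condensation: the enolates at C4 and C2 could only form strained four-membered rings reversibly, O-acylation to the enol lactone is reversed by alkoxide, and slow addition at high dilution holds back intermolecular aldol and Claisen paths. All equilibria drain into the delocalised potassium dionate 7, from which acid releases 8.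

Step 4
Reactants: 8 2-(2-methoxyphenoxy)cyclohexane-1,3-dione
Product: 9 3-bromo-2-(2-methoxyphenoxy)cyclohex-2-en-1-one
Conditions: (COBr)2 (1.2 equiv), DMF (cat.), CH2Cl2, 0 °C to rt
Reagents that add atoms: oxalyl bromide, O=C(Br)C(=O)Br
Why: Vilsmeier-type deoxybromination of a vinylogous acid, in which the bromoiminium salt activates the enol oxygen and bromide replaces it by addition–elimination, and since 8 is mirror-symmetric either carbonyl gives the same β-bromo enone.

Step 5
Reactants: 9 3-bromo-2-(2-methoxyphenoxy)cyclohex-2-en-1-one
Product: 11 1-bromo-2-(2-methoxyphenoxy)-3-(trimethylsilyloxy)cyclohexa-1,3-diene, via lithium dienolate 10 (not isolated)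
Conditions: lithium diisopropylamide (commercial solution, 1.1 equiv), THF, −78 °C; then TMSCl, −78 to 0 °C; pentane, cold aq NaHCO3 wash, used crude
Reagents that add atoms: chlorotrimethylsilane, C[Si](C)(C)Cl
Why: Kinetic α'-deprotonation of the enone at C6 by a hindered amide base gives the cross-conjugated dienolate, which is silylated on oxygen (silyl enol ether formation), the low temperature protecting the β-bromo enone from conjugate addition–elimination.

Step 6
Reactants: 11 1-bromo-2-(2-methoxyphenoxy)-3-(trimethylsilyloxy)cyclohexa-1,3-diene
Product: 13 3-bromo-2-(2-methoxyphenoxy)phenol, via aryl trimethylsilyl ether 12 (not isolated)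
Conditions: DDQ (1.1 equiv), 2,4,6-collidine, toluene, 0 °C to rt; then 1 M HCl, THF, rt
Reagents that add atoms: none
Why: DDQ dehydrogenation of a silyl dienol ether, in which hydride abstraction from the allylic CH2 gives an oxygen-stabilised arenium-type cation that loses a proton to become aromatic, and mild acid then cleaves the labile aryl O–Si bond without touching the C–Br bond or the methyl ether.

Step 7
Reactants: 13 3-bromo-2-(2-methoxyphenoxy)phenol
Product: 14 3-bromo-2-(2-hydroxyphenoxy)phenol
Conditions: BBr3 (3 equiv), CH2Cl2, −78 °C to rt; then H2O
Reagents that add atoms: none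
Why: Lewis-acid cleavage of an aryl methyl ether, in which boron binds the methoxy oxygen and bromide attacks the methyl carbon by SN2, whereas the diaryl ether offers no sp3 carbon for attack and survives, and water hydrolyses the B–O bonds on work-up.

Step 8
Reactants: 14 3-bromo-2-(2-hydroxyphenoxy)phenol
Product: 15 3,4,6-tribromo-2-(3,5-dibromo-2-hydroxyphenoxy)phenol (CNP0163911.0)
Conditions: Br2 (4.0 equiv), AcOH, rt
Reagents that add atoms: bromine, BrBr
Why: Electrophilic aromatic bromination steered by the free hydroxyl as the strongest donor on each ring, so that ring A should react at C2 (ortho) and C4 (para) and ring B at C3' (ortho) and C5' (para), while the remaining CH positions C3, C5 and C4' are meta to hydroxyl and flanked by bromine, which should stop uptake after four equivalents.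

## Compound list

1 | methyl 5-chloro-5-oxopentanoate | COC(=O)CCCC(Cl)=O | starting material
2 | trimethylsilyldiazomethane | C[Si](C)(C)C=[N+]=[N-] | starting material
3 | methyl 6-diazo-5-oxohexanoate | COC(=O)CCCC(=O)C=[N+]=[N-] | intermediate
4 | methyl 6-bromo-5-oxohexanoate | COC(=O)CCCC(=O)CBr | intermediate
5 | guaiacol (2-methoxyphenol) | COc1ccccc1O | starting material
6 | methyl 6-(2-methoxyphenoxy)-5-oxohexanoate | COC(=O)CCCC(=O)COc1ccccc1OC | intermediate
7 | potassium 2-(2-methoxyphenoxy)-3-oxocyclohex-1-en-1-olate | COc1ccccc1OC1=C([O-])CCCC1=O.[K+] | intermediate
8 | 2-(2-methoxyphenoxy)cyclohexane-1,3-dione | COc1ccccc1OC1C(=O)CCCC1=O | intermediate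
9 | 3-bromo-2-(2-methoxyphenoxy)cyclohex-2-en-1-one | COc1ccccc1OC1=C(Br)CCCC1=O | intermediate
10 | lithium 5-bromo-6-(2-methoxyphenoxy)cyclohexa-1,5-dien-1-olate | COc1ccccc1OC1=C(Br)CCC=C1[O-].[Li+] | intermediate
11 | 1-bromo-2-(2-methoxyphenoxy)-3-(trimethylsilyloxy)cyclohexa-1,3-diene | COc1ccccc1OC1=C(Br)CCC=C1O[Si](C)(C)C | intermediate
12 | 1-bromo-2-(2-methoxyphenoxy)-3-(trimethylsilyloxy)benzene | COc1ccccc1Oc1c(Br)cccc1O[Si](C)(C)C | intermediate
13 | 3-bromo-2-(2-methoxyphenoxy)phenol | COc1ccccc1Oc1c(O)cccc1Br | intermediate
14 | 3-bromo-2-(2-hydroxyphenoxy)phenol | Oc1ccccc1Oc1c(O)cccc1Br | intermediate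
15 | 3,4,6-tribromo-2-(3,5-dibromo-2-hydroxyphenoxy)phenol (achiral) | Oc1c(Br)cc(Br)cc1Oc1c(O)c(Br)cc(Br)c1Br | target

## Step count and risks

Total step count: 8
Longest linear sequence: 8 steps (from 1 to 15)

Steps most likely to fail:

1. Step 3 (key step). Bimolecular aldol or Claisen condensation of the keto ester, or base-induced loss of the aryloxide, may outrun ring closure. In the fallback the ring is taken preformed and the C2–O bond is made instead. Commercial cyclohexane-1,3-dione undergoes diazo transfer (4-acetamidobenzenesulfonyl azide, Et3N, MeCN, rt) to give 2-diazocyclohexane-1,3-dione F1. The rhodium carbenoid generated from it with Rh2(OAc)4 (cat., 1,2-dichloroethane, reflux) then inserts into the O–H bond of guaiacol. This fallback sets out from 5 and comes back to the route at 8.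

2. Step 5. The amide base may attack the bromine-bearing β-carbon or deprotonate at the γ-position with decomposition, or the labile silyl dienol ether may be hydrolysed back to the enone before it can be oxidised. The fallback uses halogenation and dehydrohalogenation, with no strong base and no silyl ether. Heating 9 with CuBr2 (2 equiv) in EtOAc/CHCl3 at reflux should brominate the ketone through its enol to give racemic 3,6-dibromo-2-(2-methoxyphenoxy)cyclohex-2-en-1-one F2. Li2CO3 and LiBr in DMF at 120 °C should then remove HBr, and the resulting dienone tautomerises to the phenol. This fallback sets out from 9, bypasses steps 5 and 6, and comes back at 13.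

3. Step 8. The two rings compete for bromine. Uneven uptake, incomplete substitution at the crowded C5' position, or ipso attack leading to bromodienones could give a mixture that is hard to separate. The fallback brominates one ring at a time and places the demethylation in between.
   - Compound 13 is treated with Br2 (2 equiv, AcOH, 0 °C to rt), where the free phenol of ring B should react first, to give 3,4,6-tribromo-2-(2-methoxyphenoxy)phenol F3. Any attack on the anisole ring at this stage should fall para to methoxy at C4, which must carry bromine anyway.
   - BBr3 (CH2Cl2, −78 °C to rt, then H2O) gives 3,4,6-tribromo-2-(2-hydroxyphenoxy)phenol F4.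
   - Br2 (2 equiv, AcOH, rt) then finds open activated positions only on ring A.

   This fallback sets out from 13 and comes back at 15.

## Further compounds

F1 | step 3 | 2-diazocyclohexane-1,3-dione | [N-]=[N+]=C1C(=O)CCCC1=O
F2 | step 5 | 3,6-dibromo-2-(2-methoxyphenoxy)cyclohex-2-en-1-one (racemic) | COc1ccccc1OC1=C(Br)CCC(Br)C1=O
F3 | step 8 | 3,4,6-tribromo-2-(2-methoxyphenoxy)phenol | COc1ccccc1Oc1c(O)c(Br)cc(Br)c1Br
F4 | step 8 | 3,4,6-tribromo-2-(2-hydroxyphenoxy)phenol | Oc1ccccc1Oc1c(O)c(Br)cc(Br)c1Br
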